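**Plan**

- Numbering: C8 is the quaternary oxirane carbon, C9 the oxirane CH2, C10 the exocyclic CH2O on C8, C7 the benzylic CH2O on the arene, O3 the phenol oxygen.
- Retrosynthesis: the three ester C–O bonds are cut first (angeloyl on O3, 2-methylbutanoyl on O7 and O10), then the oxirane O–C9 bond back to a C8,C9-diol, then the tertiary C8–O bond.
- Enabling feature: C8 carries one oxygen and two CH2O arms. If C10 is held as a vinyl group, C8 becomes the substituted terminus of a π-allyl unit with the C9 oxygen tethered to it, so C8–O can be made by closing a 1,3-dioxolan-2-one ring (O–C8–C9–O–C=O) from a racemic 2-aryl-2-vinyloxirane and CO2.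
- Forward: the protected aryl bromide is acylated and vinylated to the racemic oxirane; the carbonate ring closes in the key step and is then traded for the oxirane ring; the vinyl group is cut down to C10–OH; the esters go on last, angelate at the very end.
- Stereochemistry: C8 comes from the chiral bisphosphine on palladium in the key step and no later step breaks a bond at C8 (the S to R change of descriptor on acylation is a CIP ranking effect only); both acyl C2 centres come from (R)-2-methylbutanoic acid; the Z alkene comes from angelic acid.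

Key step: step 6

Assumption: the (R,R)-ligand is taken to give the (R)-carbonate 12; the sense of induction is to be confirmed on the first run, and if it is opposite the (S,S)-ligand is used with no other change.

In the names below, Ar = 4-(tert-butyldimethylsilyloxymethyl)-2-(4-methoxybenzyloxy)phenyl.

**Step 1**
Reactants: 1 methyl 4-bromo-3-hydroxybenzoate
Product: 2 methyl 4-bromo-3-(4-methoxybenzyloxy)benzoate
Conditions: 4-methoxybenzyl chloride, K2CO3, Bu4NI (cat.), DMF, 60 °C
Reagents that add atoms: 4-methoxybenzyl chloride, COc1ccc(CCl)cc1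
Why: Williamson etherification, in which the phenoxide formed with K2CO3 displaces chloride from the benzylic halide (SN2) while the methyl ester is inert.

**Step 2**
Reactants: 2 methyl 4-bromo-3-(4-methoxybenzyloxy)benzoate
Product: 3 [4-bromo-3-(4-methoxybenzyloxy)phenyl]methanol
Conditions: i-Bu2AlH, CH2Cl2, −78 → 0 °C; aqueous potassium sodium tartrate work-up
Reagents that add atoms: none
Why: Hydride reduction of the benzoate ester by i-Bu2AlH should stop at the benzylic alcohol and leave the aryl bromide and the benzyl ether untouched.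

**Step 3**
Reactants: 3 [4-bromo-3-(4-methoxybenzyloxy)phenyl]methanol
Product: 4 [4-bromo-3-(4-methoxybenzyloxy)benzyloxy](tert-butyl)dimethylsilane
Conditions: tert-butyldimethylsilyl chloride, imidazole, DMF, rt
Reagents that add atoms: tert-butyldimethylsilyl chloride, CC(C)(C)[Si](C)(C)Cl
Why: Corey silylation of the primary alcohol masks C7–OH as an ether that is stable to organolithium, Grignard and carbonate reagents.

**Step 4**
Reactants: 4 [4-bromo-3-(4-methoxybenzyloxy)benzyloxy](tert-butyl)dimethylsilane; 5 2-chloro-N-methoxy-N-methylacetamide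
Product: 8 2-chloro-1-Ar-ethan-1-one, via aryllithium 6 (not isolated), via lithium hemiaminal alkoxide 7 (not isolated)
Conditions: n-BuLi, THF, −78 °C; then 5, −78 → −20 °C; aq NH4Cl
Reagents that add atoms: none
Why: Bromine–lithium exchange at −78 °C is faster than any attack on the ethers, and the Weinreb ketone synthesis holds the adduct as a chelated tetrahedral alkoxide until work-up, so the chloromethyl ketone should form without over-addition or loss of chloride.

**Step 5**
Reactants: 8 2-chloro-1-Ar-ethan-1-one
Product: 10 racemic 2-Ar-2-vinyloxirane, via bromomagnesium chlorohydrin alkoxide 9 (not isolated)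
Conditions: CH2=CHMgBr, THF, −78 → 0 °C; then MeOH, K2CO3, rt
Reagents that add atoms: vinylmagnesium bromide, C=C[Mg]Br
Why: Grignard 1,2-addition to the ketone outpaces displacement of chloride at low temperature, and the tertiary chlorohydrin then closes by intramolecular Williamson reaction (3-exo-tet) to the racemic oxirane that the next step requires.

**Step 6**
Reactants: 10 racemic 2-Ar-2-vinyloxirane; 11 carbon dioxide
Product: 12 (R)-4-Ar-4-vinyl-1,3-dioxolan-2-one
Conditions: 11 (1 atm), Pd2(dba)3·CHCl3 (2.5 mol%), (R,R)-N,N'-(cyclohexane-1,2-diyl)bis[2-(diphenylphosphino)benzamide] (7.5 mol%), CH2Cl2, 0 °C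
Reagents that add atoms: none
Why: Zerovalent palladium opens either enantiomer of 10 by anti oxidative addition to a zwitterionic π-allyl complex of divalent palladium bearing a CH2O alkoxide, and the two diastereomeric complexes exchange allyl faces by η3–η1–η3 shifts through the unsubstituted CH2 terminus faster than they are trapped. The alkoxide adds to CO2 and the resulting carbonate oxygen attacks the aryl-bearing terminus C8 on the face opposite palladium, which closes the 1,3-dioxolan-2-one ring in a 5-exo mode and releases the catalyst. The closest known reaction is the palladium-catalysed dynamic kinetic asymmetric addition of CO2 or hydrogencarbonate to 2-methyl-2-vinyloxirane with the same ligand family. The C8 configuration is set by the chiral pocket of the C2-symmetric ligand, which makes ring closure of one of the equilibrating π-allyl diastereomers faster (Curtin–Hammett control). The step needs attack at the substituted terminus, which the tether secures because closure at the far terminus would need a seven-membered ring, and it needs equilibration to outrun closure, which the free CH2 terminus of the vinyl group secures. A CO2 atmosphere at 0 °C and a quench at full conversion should keep the product carbonate from re-ionising and losing enantiomeric purity.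

**Step 7**
Reactants: 12 (R)-4-Ar-4-vinyl-1,3-dioxolan-2-one
Product: 13 (R)-2-Ar-but-3-ene-1,2-diol
Conditions: K2CO3 (0.2 equiv), MeOH, 0 °C → rt
Reagents that add atoms: none
Why: Base-catalysed transesterification of the cyclic carbonate releases the diol with dimethyl carbonate as the leaving fragment, and no bond at C8 is broken, so its configuration is kept.

**Step 8**
Reactants: 13 (R)-2-Ar-but-3-ene-1,2-diol
Product: 15 (R)-2-Ar-2-vinyloxirane, via sodium alkoxide tosylate 14 (not isolated)
Conditions: NaH, THF, 0 °C; then 1-(4-toluenesulfonyl)imidazole, 0 °C → rt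
Reagents that add atoms: none
Why: In this one-flask diol-to-oxirane conversion the primary alkoxide is sulfonylated selectively and the tertiary alkoxide displaces the tosylate at C9 (3-exo-tet intramolecular Williamson reaction), so the C8–O bond is untouched and the configuration is retained.

**Step 9**
Reactants: 15 (R)-2-Ar-2-vinyloxirane
Product: 17 [(S)-2-Ar-oxiran-2-yl]methanol, via ozonide 16 (not isolated)
Conditions: O3, CH2Cl2, NaHCO3, −78 °C (Sudan Red 7B end point); then NaBH4, MeOH, −78 → 0 °C
Reagents that add atoms: ozone, [O-][O+]=O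
Why: Criegee ozonolysis of the terminal alkene, stopped at the dye end point to spare the anisyl ether, followed by borohydride reduction of the ozonide should give the C10 alcohol, and the quaternary C8 cannot epimerise.

**Step 10**
Reactants: 17 [(S)-2-Ar-oxiran-2-yl]methanol
Product: 18 {(S)-2-[4-(hydroxymethyl)-2-(4-methoxybenzyloxy)phenyl]oxiran-2-yl}methanol
Conditions: Bu4NF, THF, 0 °C
Reagents that add atoms: none
Why: Fluoride-induced Si–O cleavage frees C7–OH, and the only base-induced pathway open to the epoxy alcohol, the Payne rearrangement, is degenerate here and returns the same enantiomer.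

**Step 11**
Reactants: 18 {(S)-2-[4-(hydroxymethyl)-2-(4-methoxybenzyloxy)phenyl]oxiran-2-yl}methanol; 19 (R)-2-methylbutanoic acid
Product: 20 {(R)-2-[2-(4-methoxybenzyloxy)-4-{[(R)-2-methylbutanoyloxy]methyl}phenyl]oxiran-2-yl}methyl (R)-2-methylbutanoate
Conditions: 19 (2.5 equiv), dicyclohexylcarbodiimide, DMAP (cat.), CH2Cl2, 0 °C → rt
Reagents that add atoms: none
Why: Steglich esterification acylates both primary hydroxyls under near-neutral conditions that spare the oxirane and do not enolise the α-stereocentre of the acid.

**Step 12**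
Reactants: 20 {(R)-2-[2-(4-methoxybenzyloxy)-4-{[(R)-2-methylbutanoyloxy]methyl}phenyl]oxiran-2-yl}methyl (R)-2-methylbutanoate
Product: 21 {(R)-2-[2-hydroxy-4-{[(R)-2-methylbutanoyloxy]methyl}phenyl]oxiran-2-yl}methyl (R)-2-methylbutanoate
Conditions: DDQ, CH2Cl2/pH 7 phosphate buffer, 0 °C → rt; crude phenol used at once
Reagents that add atoms: none
Why: In this oxidative debenzylation DDQ abstracts hydride from the electron-rich anisyl CH2 and water cleaves the oxocarbenium ion to the phenol, while the buffer keeps the acidic hydroquinone away from the oxirane.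

**Step 13**
Reactants: 21 {(R)-2-[2-hydroxy-4-{[(R)-2-methylbutanoyloxy]methyl}phenyl]oxiran-2-yl}methyl (R)-2-methylbutanoate; 22 angelic acid
Product: 24 {(R)-2-[2-{[(Z)-2-methylbut-2-enoyl]oxy}-4-{[(R)-2-methylbutanoyloxy]methyl}phenyl]oxiran-2-yl}methyl (R)-2-methylbutanoate, via mixed anhydride 23 (not isolated)
Conditions: 22, 2,4,6-trichlorobenzoyl chloride, Et3N, toluene, rt; then 21, Et3N, 0 °C → rt
Reagents that add atoms: none
Why: Yamaguchi-type acylation through the mixed anhydride without DMAP is the protocol that transfers an angeloyl group without Z to E isomerisation, and the phenol should attack the less hindered carbonyl under a mild amine base that avoids a free phenoxide next to the oxirane.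

**Compound list**

1 | methyl 4-bromo-3-hydroxybenzoate | COC(=O)c1ccc(Br)c(O)c1 | starting material
2 | methyl 4-bromo-3-(4-methoxybenzyloxy)benzoate | COC(=O)c1ccc(Br)c(OCc2ccc(OC)cc2)c1 | intermediate
3 | [4-bromo-3-(4-methoxybenzyloxy)phenyl]methanol | OCc1ccc(Br)c(OCc2ccc(OC)cc2)c1 | intermediate
4 | [4-bromo-3-(4-methoxybenzyloxy)benzyloxy](tert-butyl)dimethylsilane | CC(C)(C)[Si](C)(C)OCc1ccc(Br)c(OCc2ccc(OC)cc2)c1 | intermediate
5 | 2-chloro-N-methoxy-N-methylacetamide | CON(C)C(=O)CCl | starting material
6 | Ar-lithium (aryllithium from 4) | [Li]c1ccc(CO[Si](C)(C)C(C)(C)C)cc1OCc1ccc(OC)cc1 | intermediate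
7 | lithium 2-chloro-1-Ar-1-[methoxy(methyl)amino]ethan-1-olate (racemic tetrahedral adduct) | [Li]OC(CCl)(N(C)OC)c1ccc(CO[Si](C)(C)C(C)(C)C)cc1OCc1ccc(OC)cc1 | intermediate
8 | 2-chloro-1-Ar-ethan-1-one | O=C(CCl)c1ccc(CO[Si](C)(C)C(C)(C)C)cc1OCc1ccc(OC)cc1 | intermediate
9 | bromomagnesium alkoxide of racemic 1-chloro-2-Ar-but-3-en-2-ol | Br[Mg]OC(CCl)(C=C)c1ccc(CO[Si](C)(C)C(C)(C)C)cc1OCc1ccc(OC)cc1 | intermediate
10 | racemic 2-Ar-2-vinyloxirane | COc1ccc(COc2cc(CO[Si](C)(C)C(C)(C)C)ccc2C2(C=C)CO2)cc1 | intermediate
11 | carbon dioxide | O=C=O | starting material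
12 | (R)-4-Ar-4-vinyl-1,3-dioxolan-2-one | COc1ccc(COc2cc(CO[Si](C)(C)C(C)(C)C)ccc2[C@]2(C=C)COC(=O)O2)cc1 | intermediate
13 | (R)-2-Ar-but-3-ene-1,2-diol | COc1ccc(COc2cc(CO[Si](C)(C)C(C)(C)C)ccc2[C@](O)(C=C)CO)cc1 | intermediate
14 | sodium alkoxide of (R)-2-Ar-2-hydroxybut-3-en-1-yl 4-methylbenzenesulfonate | COc1ccc(COc2cc(CO[Si](C)(C)C(C)(C)C)ccc2[C@](O[Na])(C=C)COS(=O)(=O)c2ccc(C)cc2)cc1 | intermediate
15 | (R)-2-Ar-2-vinyloxirane | COc1ccc(COc2cc(CO[Si](C)(C)C(C)(C)C)ccc2[C@]2(C=C)CO2)cc1 | intermediate
16 | 3-[(R)-2-Ar-oxiran-2-yl]-1,2,4-trioxolane (mixture at the trioxolane carbon) | COc1ccc(COc2cc(CO[Si](C)(C)C(C)(C)C)ccc2[C@]2(C3OCOO3)CO2)cc1 | intermediate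
17 | [(S)-2-Ar-oxiran-2-yl]methanol | COc1ccc(COc2cc(CO[Si](C)(C)C(C)(C)C)ccc2[C@]2(CO)CO2)cc1 | intermediate
18 | {(S)-2-[4-(hydroxymethyl)-2-(4-methoxybenzyloxy)phenyl]oxiran-2-yl}methanol | COc1ccc(COc2cc(CO)ccc2[C@]2(CO)CO2)cc1 | intermediate
19 | (R)-2-methylbutanoic acid | CC[C@@H](C)C(=O)O | starting material
20 | {(R)-2-[2-(4-methoxybenzyloxy)-4-{[(R)-2-methylbutanoyloxy]methyl}phenyl]oxiran-2-yl}methyl (R)-2-methylbutanoate | COc1ccc(COc2cc(COC(=O)[C@H](C)CC)ccc2[C@]2(COC(=O)[C@H](C)CC)CO2)cc1 | intermediate
21 | {(R)-2-[2-hydroxy-4-{[(R)-2-methylbutanoyloxy]methyl}phenyl]oxiran-2-yl}methyl (R)-2-methylbutanoate | Oc1cc(COC(=O)[C@H](C)CC)ccc1[C@]1(COC(=O)[C@H](C)CC)CO1 | intermediate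
22 | angelic acid, (Z)-2-methylbut-2-enoic acid | C/C=C(/C)C(=O)O | starting material
23 | (Z)-2-methylbut-2-enoic 2,4,6-trichlorobenzoic anhydride | C/C=C(/C)C(=O)OC(=O)c1c(Cl)cc(Cl)cc1Cl | intermediate
24 | {(R)-2-[2-{[(Z)-2-methylbut-2-enoyl]oxy}-4-{[(R)-2-methylbutanoyloxy]methyl}phenyl]oxiran-2-yl}methyl (R)-2-methylbutanoate, CNP0166772.1 | C/C=C(/C)C(=O)Oc1cc(COC(=O)[C@H](C)CC)ccc1[C@]1(COC(=O)[C@H](C)CC)CO1 | target

**Step count and risks**

Total step count: 13. Longest linear sequence: 13 steps (1 to 24); 5, 11, 19 and 22 are used as bought.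

Steps most likely to fail:

1. Step 6. The aryl-substituted π-allyl complexes may close faster than they equilibrate, or the product carbonate may re-ionise on palladium, so that the enantiomeric purity is low or erodes with time; the zwitterion may also drain away by hydride shift. The fallback sets out from 10 and comes back at 13. Oxirane 10 is carboxylated with CO2 under achiral Pd(PPh3)4 in THF to the racemic 4-Ar-4-vinyl-1,3-dioxolan-2-one F1. F1 is then submitted to the known enantioconvergent decarboxylative allylic substitution with water (Pd2(dba)3·CHCl3, a chiral phosphoramidite, Et3B as co-catalyst, aqueous THF), which delivers hydroxide to C8 of the π-allyl intermediate and gives diol 13 directly, a product that cannot re-ionise.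

2. Step 13. The angeloyl group may isomerise from Z to E during acyl transfer, and the ortho-hydroxyaryl oxirane freed in step 12 may open under phenoxide assistance before it is acylated. The fallback sets out from 21 and ends at 24. Phenol 21 is esterified with 2-[bis(2,2,2-trifluoroethoxy)phosphoryl]propanoic acid (dicyclohexylcarbodiimide, CH2Cl2, 0 °C) to the aryl 2-phosphonopropanoate F2, which carries no isomerisable alkene. A Still–Gennari olefination of F2 with acetaldehyde (KN(SiMe3)2, 18-crown-6, THF, −78 °C) then builds the Z alkene under kinetic control and gives 24.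

3. Step 9. Ozone may over-oxidise the anisyl ether or the electron-rich arene, and acidic or peroxidic by-products may open the aryl oxirane before reduction. The fallback sets out from 15 and comes back at 17. The vinyl group of 15 is dihydroxylated (OsO4 cat., N-methylmorpholine N-oxide, acetone/water) to the 1-[(R)-2-Ar-oxiran-2-yl]ethane-1,2-diol F3. F3 is cleaved with NaIO4 in buffered aqueous THF to the (R)-2-Ar-oxirane-2-carbaldehyde F4, and F4 is reduced with NaBH4 in MeOH at 0 °C to 17.

**Further compounds**

F1 | step 6 | racemic 4-Ar-4-vinyl-1,3-dioxolan-2-one | COc1ccc(COc2cc(CO[Si](C)(C)C(C)(C)C)ccc2C2(C=C)COC(=O)O2)cc1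
F2 | step 13 | {(R)-2-[2-({2-[bis(2,2,2-trifluoroethoxy)phosphoryl]propanoyl}oxy)-4-{[(R)-2-methylbutanoyloxy]methyl}phenyl]oxiran-2-yl}methyl (R)-2-methylbutanoate | CC(C(=O)Oc1cc(COC(=O)[C@H](C)CC)ccc1[C@]1(COC(=O)[C@H](C)CC)CO1)P(=O)(OCC(F)(F)F)OCC(F)(F)F
F3 | step 9 | 1-[(R)-2-Ar-oxiran-2-yl]ethane-1,2-diol (mixture at the new carbinol carbon) | COc1ccc(COc2cc(CO[Si](C)(C)C(C)(C)C)ccc2[C@]2(C(O)CO)CO2)cc1
F4 | step 9 | (R)-2-Ar-oxirane-2-carbaldehyde | COc1ccc(COc2cc(CO[Si](C)(C)C(C)(C)C)ccc2[C@]2(C=O)CO2)cc1
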